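**Retrosynthesis**
1. Remove the TES group from the 12-OH (last step). Before that, the C7–C8 bond comes from an anti-aldol of the C8 lithium enolate of iodoenone **13** (ring plus ω-chain) with Z-enal **5** (C1–C7 chain), with in-situ O-acetylation of the aldolate.
2. **13** comes from α-iodination of TES ether **12**, which comes from hydroxyenone **11**. **11** comes from MnO2 oxidation of cis-diol **10**, which comes from Z-selective cross-metathesis of allyl compound **7** with 1-heptene.
3. **7** is made by anti-to-OTBS 1,2-addition of allylmagnesium bromide to (R)-4-OTBS-cyclopentenone **6**. This transfers the C4 chirality to the tertiary C12 carbinol.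
4. Enal **5** comes from 5-hexynoic acid by hydroxymethylation, esterification, Lindlar reduction and oxidation.
5. The cyclopentenone ring is present in **6** from the start, so no ring is formed in the route.

**Assumption:** (R)-4-(tert-butyldimethylsilyloxy)cyclopent-2-en-1-one (**6**) is available as the single enantiomer.

Target configuration from the SMILES: 7S, 8R, 12S. The C8 side chain is cis to the 12-OH and trans to the octenyl chain. The C7/C8 relationship is anti.

---

**Step 1**
Reactants: **1** 5-hexynoic acid
Product: **2** 7-hydroxyhept-5-ynoic acid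
Conditions: n-BuLi (2.2 equiv), THF, −78 → 0 °C; then (CH2O)n, 0 °C → rt; H3O+ work-up
Reagents that add atoms: paraformaldehyde (formaldehyde), C=O
Why: The carboxylate/alkynyl dianion adds through the alkynyl carbon to formaldehyde (acetylide hydroxymethylation), giving the propargylic alcohol.

**Step 2**
Reactants: **2**
Product: **3** methyl 7-hydroxyhept-5-ynoate
Conditions: MeI, K2CO3, DMF, rt
Reagents that add atoms: MeI, CI
Why: Carboxylate O-alkylation (SN2) is selective over the neutral propargylic alcohol.

**Step 3**
Reactants: **3**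
Product: **4** methyl (5Z)-7-hydroxyhept-5-enoate
Conditions: H2 (1 atm), Lindlar Pd/CaCO3/Pb, quinoline, EtOAc, rt
Reagents that add atoms: none
Why: Syn-hydrogenation over the poisoned catalyst (Lindlar semihydrogenation) gives the cis alkene, setting the C5=C6 Z geometry.

**Step 4**
Reactants: **4**
Product: **5** methyl (5Z)-7-oxohept-5-enoate
Conditions: Dess–Martin periodinane, NaHCO3, CH2Cl2, 0 °C
Reagents that add atoms: none
Why: Buffered mild oxidation of the primary allylic alcohol (Dess–Martin oxidation) avoids Z→E isomerization.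

**Step 5**
Reactants: **6** (4R)-4-(TBSO)cyclopent-2-en-1-one
Product: **7** (1S,4R)-1-allyl-4-(TBSO)cyclopent-2-en-1-ol
Conditions: allylMgBr, CeCl3, THF, −78 °C
Reagents that add atoms: allylmagnesium bromide, C=CC[Mg]Br
Why: Organocerium 1,2-addition to the enone carbonyl (Luche-type) occurs anti to the bulky C4-OTBS group. The allyl group ends up trans to OTBS and the new OH cis to it, which sets the future C12 (S) centre.

**Step 6**
Reactants: **7**; **8** 1-heptene
Product: **9** (1S,4R)-4-(TBSO)-1-[(2Z)-oct-2-en-1-yl]cyclopent-2-en-1-ol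
Conditions: Z-selective cyclometalated Ru-carbene catalyst (3 mol %), THF, 35 °C, dynamic vacuum to remove ethylene
Reagents that add atoms: none beyond reactant **8**
Why: Z-selective cross-metathesis of the terminal allyl alkene with 1-heptene builds the C14=C15 (Z) ω-chain. The ring enone-free, hindered cyclopentenol alkene is unreactive.

**Step 7**
Reactants: **9**
Product: **10** (1S,4R)-1-[(2Z)-oct-2-en-1-yl]cyclopent-2-ene-1,4-diol
Conditions: HF·pyridine, pyridine/THF, 0 °C → rt
Reagents that add atoms: none
Why: Buffered fluoride cleaves the secondary TBS ether (silyl deprotection) without ionising the tertiary allylic alcohol.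

**Step 8**
Reactants: **10**
Product: **11** (4S)-4-hydroxy-4-[(2Z)-oct-2-en-1-yl]cyclopent-2-en-1-one
Conditions: activated MnO2 (15 equiv), CH2Cl2, rt
Reagents that add atoms: none
Why: MnO2 oxidises only the secondary allylic alcohol (allylic oxidation). The C4 stereocentre is destroyed here, and the tertiary C12 (S) centre is retained.

**Step 9**
Reactants: **11**
Product: **12** (4S)-4-[(2Z)-oct-2-en-1-yl]-4-(triethylsilyloxy)cyclopent-2-en-1-one
Conditions: TESOTf, 2,6-lutidine, CH2Cl2, −78 → 0 °C
Reagents that add atoms: TESOTf, CC[Si](CC)(CC)OS(=O)(=O)C(F)(F)F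
Why: Silylation masks the tertiary OH (as a TES ether) so that the later aldolate is a single alkoxide and can be acetylated selectively.

**Step 10**
Reactants: **12**
Product: **13** (4S)-2-iodo-4-[(2Z)-oct-2-en-1-yl]-4-(triethylsilyloxy)cyclopent-2-en-1-one
Conditions: I2, pyridine/CH2Cl2 (1:1), cat. DMAP, 0 °C → rt, dark
Reagents that add atoms: I2, II
Why: Pyridine/DMAP conjugate addition, α-iodination and elimination (Johnson α-iodination of enones) installs the C10 vinyl iodide, and I2·base does not add to the isolated Z-alkene.

**Step 11**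
Reactants: **13**; **5**
Product: **14** the 12-O-TES ether of the target (7-OAc)
Conditions: LDA (1.0 equiv), THF, −78 °C, 45 min; add **5** (1.2 equiv), −78 °C, 30 min; then Ac2O (6 equiv), −78 → −20 °C
Reagents that add atoms: Ac2O, CC(=O)OC(C)=O
Why: The only enolizable site is C8, giving the ring-constrained (E)-lithium enolate. It adds to the aldehyde through a Zimmerman–Traxler chair (anti-aldol, C7 S) on the face anti to the C12 octenyl chain (C8 R), and Ac2O traps the aldolate, which prevents retro-aldol and E1cB loss of the β-oxygen.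

**Step 12**
Reactants: **14**
Product: **15** 7-acetoxy-7,8-dihydroiodovulone I (target)
Conditions: HF·pyridine, pyridine/THF, 0 °C → rt
Reagents that add atoms: none
Why: Buffered fluoride removes the tertiary TES ether (silyl deprotection), and the acetate, methyl ester, vinyl iodide, Z-alkenes and C8/C7 centres are untouched under these non-basic conditions.

---

**Final check:**
- The ring is a cyclopentenone with C9=O, C10–I, C11=CH, a C12 carbinol carrying the (Z)-oct-2-enyl chain, and C8 carrying CH(OAc)–CH=CH(Z)–(CH2)3CO2Me.
- All atoms balance, for example **14** C29H47IO6Si → **15** C23H33IO6.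
- The only stereocentres, C12, C8 and C7, are set in steps 5 and 11, and no later step is basic or acidic enough to epimerise them.

**Compound list**

| # | Name | SMILES | Role |
|---|---|---|---|
| 1 | 5-hexynoic acid | C#CCCCC(=O)O | starting material |
| 2 | 7-hydroxyhept-5-ynoic acid | OCC#CCCCC(=O)O | intermediate |
| 3 | methyl 7-hydroxyhept-5-ynoate | OCC#CCCCC(=O)OC | intermediate |
| 4 | methyl (5Z)-7-hydroxyhept-5-enoate | OC/C=C\CCCC(=O)OC | intermediate |
| 5 | methyl (5Z)-7-oxohept-5-enoate | O=C/C=C\CCCC(=O)OC | intermediate |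
| 6 | (4R)-4-(TBSO)cyclopent-2-en-1-one | O=C1C=C[C@H](O[Si](C)(C)C(C)(C)C)C1 | starting material |
| 7 | (1S,4R)-1-allyl-4-(TBSO)cyclopent-2-en-1-ol | C=CC[C@@]1(O)C=C[C@H](O[Si](C)(C)C(C)(C)C)C1 | intermediate |
| 8 | 1-heptene | C=CCCCCC | starting material |
| 9 | (1S,4R)-4-(TBSO)-1-[(2Z)-oct-2-enyl]cyclopent-2-en-1-ol | CCCCC/C=C\C[C@@]1(O)C=C[C@H](O[Si](C)(C)C(C)(C)C)C1 | intermediate |
| 10 | (1S,4R)-1-[(2Z)-oct-2-enyl]cyclopent-2-ene-1,4-diol | CCCCC/C=C\C[C@@]1(O)C=C[C@H](O)C1 | intermediate |
| 11 | (4S)-4-hydroxy-4-[(2Z)-oct-2-enyl]cyclopent-2-en-1-one | CCCCC/C=C\C[C@@]1(O)C=CC(=O)C1 | intermediate |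
| 12 | (4S)-4-[(2Z)-oct-2-enyl]-4-(TESO)cyclopent-2-en-1-one | CCCCC/C=C\C[C@@]1(O[Si](CC)(CC)CC)C=CC(=O)C1 | intermediate |
| 13 | (4S)-2-iodo-4-[(2Z)-oct-2-enyl]-4-(TESO)cyclopent-2-en-1-one | CCCCC/C=C\C[C@@]1(O[Si](CC)(CC)CC)C=C(I)C(=O)C1 | intermediate |
| 14 | 12-O-TES ether of target | CCCCC/C=C\C[C@@]1(O[Si](CC)(CC)CC)C=C(I)C(=O)[C@@H]1[C@H](/C=C\CCCC(=O)OC)OC(C)=O | intermediate |
| 15 | 7-acetoxy-7,8-dihydroiodovulone I | CCCCC/C=C\C[C@@]1(O)C=C(I)C(=O)[C@@H]1[C@H](/C=C\CCCC(=O)OC)OC(C)=O | target |

**Total steps:** 12.
**Longest linear sequence:** 8 (steps 5–12, starting from **6**).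

**Three steps most likely to fail**
1. **Step 6 (Z-selective cross-metathesis):** conversion or Z/E ratio may be poor because of the hindered tertiary homoallylic alcohol. Fallback: cleave the allyl group (OsO4/NaIO4) on the silylated diol derivative, then run a salt-free Z-selective Wittig with hexylidenetriphenylphosphorane to build the C14=C15 Z-alkene.
2. **Step 10 (α-iodination next to the quaternary C12):** attack at the hindered β-carbon may be slow, and I2 may isomerise the Z-alkene. Fallback: brominate the enone (Br2, then Et3N) to the α-bromoenone, then convert it to the vinyl iodide by Cu-catalysed halogen exchange (CuI, NaI, N,N′-dimethylethylenediamine, dioxane).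
3. **Step 11 (aldol diastereoselectivity and enolate chemistry of the iodoenone):** the dr may be low or the iodoenone enolate may decompose. Fallback: make the silyl dienol ether of **13** (TESOTf, Et3N) and run a Lewis-acid Mukaiyama aldol with **5**, then acetylate (Ac2O, pyridine) as a separate step.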